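Readings and results are simulated with made-up constants, and the scatter is random.

Late in the beta run L was still climbing, but slowly, and the meeting on these flasks began there. L is read in percent of the X charged.

| flask | X | G | Q | remark | time |
|---|---|---|---|---|---|
| beta | 0.15 M | 0.60 equiv | 25 mM (held) | run made earlier |  |
| epsilon | 0.10 M | 0.60 equiv | 25 mM (held) | run made earlier |  |
| theta | 0.22 M | 0.60 equiv | 25 mM (held) | run made earlier |  |
| delta | 0.15 M | 1.2 equiv | 25 mM (held) | run made earlier |  |
| green | 0.15 M | 0.600 equiv (fed, over 1.0 min) | 25 mM (held) | all else is in the flask from the start; the feed brings no volume worth counting | 5.0 min |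
| blue | 0.15 M | 0.600 equiv | 25 mM (held) | everything together at the start | 5.0 min |
| amber | 0.15 M (fed, over 1.0 min) | 0.600 equiv | 25 mM (held) | all else is in the flask from the start; the feed brings no volume worth counting | 5.0 min |
| violet | 0.15 M (in portions, 2, over 1.0 min) | 0.600 equiv | 25 mM (held) | first portion at the start, last at 1.0 min | 5.0 min |

| run | time / min | L / % |
|---|---|---|
| beta | 0.417 | 4.0 |
| beta | 0.833 | 5.8 |
| beta | 1.33 | 9.3 |
| beta | 2.50 | 11.2 |
| beta | 5.00 | 13.2 |
| epsilon | 0.250 | 3.5 |
| epsilon | 0.417 | 3.1 |
| epsilon | 0.833 | 6.4 |
| epsilon | 1.50 | 8.2 |
| epsilon | 3.00 | 11.3 |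
| theta | 0.250 | 2.7 |
| theta | 0.833 | 6.5 |
| theta | 1.33 | 8.9 |
| theta | 2.00 | 10.8 |
| theta | 3.00 | 12.2 |
| delta | 0.250 | 3.5 |
| delta | 0.417 | 5.2 |
| delta | 0.833 | 7.0 |
| delta | 1.50 | 8.3 |
| delta | 3.00 | 10.0 |

(each reading ± 0.5 percentage points)

- at the start none of Q is in solution

- the flask with the highest amount of L, in percent of the X charged ("all alike" if they lie within 1.5 percentage points) (green / blue / amber / violet / all alike)
- final L, as a percentage of the X charged, in green
- final L, as a percentage of the X charged, in blue
- final L, as a percentage of the X charged, in amber
- final L, as a percentage of the X charged, in violet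

The first speaker noted that blue repeats beta, with everything together at the start, so she took blue as the zero of the scale, at the beta reading of 13.2 % after 5.00 min. A charge fed steadily over 1.0 min, she said, enters on average 0.500 min late. Violet's X, half at the start and half at 1.0 min, has the same mean delay, the first moment of the dosing profile.

She argued that such a flask is roughly the beta curve read that much earlier, which seemed fair to her since the delay is shorter than the time of reading. Beta's L rose by a reading of 2 percentage points from 2.50 min to 5.00 min. Scaled to the mean delay, that gave 0.4 points, which she named the delay loss, the points of final L given up by adding late.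

Her own reckoning therefore put amber and violet at 12.8 %. Green, where G comes late but X does not, she set at the same figure, more roughly. The delay loss is smaller than the margin, so she expected no flask to lead.

The forecast's author disagreed and named green, with 14.5 % in green, 13.2 % in blue, 11 % in amber and 12 % in violet, holding that "Green keeps G/X low early, so it should finish slightly higher". That spread of 3.5 points is wider than the margin, and on this point the meeting parted.

    X → E (k = 0.00270 s⁻¹)
    D + E → Z (k = 400 L mol⁻¹ s⁻¹)
    G + E → L (k = 130 L mol⁻¹ s⁻¹)
    G + L → J (k = 0.0880 L mol⁻¹ s⁻¹)
    Q ⇌ D, rate k5*(csat - [D]) (kL = 0.0670 s⁻¹)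

The flasks gave 12.0 % in green, 12.9 % in blue, 12.4 % in amber and 12.4 % in violet, so the answer is all alike, their spread being less than the margin. In blue, the half-life of L by the turning of G + L into J alone, the other concentrations as charged, is 1.5 min, shorter than the time of reading. Taken from blue's 12.9 %, the delay loss of 0.4 points gives 12.5 %, and amber stands at 12.4 % and violet at 12.4 %.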